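# Proposed synthesis of 6-hydroxy-7-methoxy-3-(3,4,5-trimethoxyphenyl)-4H-chromen-4-one (11) by aroyl shift in a chalcone epoxide

## The problem

The target 11 is an isoflavone: a benzene ring A is fused to a 4-pyranone ring C, and ring C carries the 3,4,5-trimethoxyphenyl ring B on C3. It has no stereocentre, and the stereocentres that appear on the way (the carbinol of 5, the two oxirane carbons of 7, the hemiacetal carbons of 10) are all erased before the end, so none is needed to steer another. The difficulty is one of position: ring B must sit on C3 and not on C2, and ring A must carry oxygen at C6, C7 and C8a with the acyl carbon C4 ortho to O1. The C6 hydroxyl is para to O1, so ring A is a masked hydroquinone that is easily oxidised once both oxygens are free, above all in base, and it should stay protected until the last step. Four aryl methyl ethers must survive the unmasking, which rules out BBr3 or AlCl3, and C2 of the pyranone is a vinylogous ester carbon that hydroxide opens, so ring C is best closed last and under acid. The enabling feature is the array C4(=O)–C3(aryl)–C2: C3 is bonded to the ketone carbon and to ring B, and C2 is at the aldehyde oxidation level (the enol ether of a formyl group with O1). Such a 2-aryl-1,3-dicarbonyl unit is what a 1,2-shift of an aroyl group onto a benzylic cation leaves behind, and ring B with its 4-methoxy group can support that cation.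

## Retrosynthesis

**11 back to 8.** The O1–C2 enol ether bond is cut and the lost water restored. Ring C then opens through the hemiacetal 10 to the hydroxy keto aldehyde 9, and masking both phenols as benzyl ethers gives 8. This is the one bond of ring C that forms by itself under acid. Cutting the C3–aryl bond instead (cross-coupling on a preformed halochromone) would carry the sensitive hydroquinone ring through halogenation and palladium chemistry. Cutting at C2 (one-carbon insertion into a deoxybenzoin) only moves the problem back to a regioselective acylation of ring A. The precursor 8 is acyclic. The forward step must remove two benzyl ethers without touching four methyl ethers; one kind of protecting group serves both phenols because they never need to be told apart.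

**8 back to 7.** The C3–C4 bond is cut by returning the aroyl group from the aryl-bearing carbon to the neighbouring carbon and closing an oxirane: the trans epoxide 7. This turns a branched 1,3-dicarbonyl into a straight three-carbon chain that an aldol can assemble, with the oxidation level already right. The neighbouring option, oxidative shift of ring B in the chalcone 6, forms the C3–aryl bond instead and needs a stoichiometric heavy-metal or hypervalent-iodine oxidant; it is held in reserve. The forward reaction must ionise the epoxide at the benzylic carbon only, move acyl rather than hydride, and keep the 2-oxygen of ring A silent.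

**7 back to 6.** The two C–O bonds of the oxirane are cut, giving the (E)-enone 6. The enone is electron-poor at the β-carbon, so a nucleophilic epoxidation is asked for, and it must deliver the trans epoxide without an ortho phenoxide present to divert it to a flavonol.

**6 back to 3 and 4.** The Cα=Cβ bond (later C2–C3) is cut as an aldol condensation through the aldol 5. All carbons of 11 then come from an acetophenone 3 and the non-enolisable aldehyde 4, and only one enolate can form.

**3 back to 1 and 2.** The two benzyl–oxygen bonds are cut. Acetophenone 1 already holds the full oxygen pattern of ring A with the methyl ether in place, so no selective methylation or arene oxidation is needed; two equivalents of benzyl bromide 2 supply the protecting groups.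

## Roads not taken

**Alternative 1:** Cut of O1–C8a. The enol of the formyl deoxybenzoin A2, which has no oxygen on the ring carbon that becomes C8a, would be oxidised at an anode at constant current. The enol oxygen would bond to the ring C–H para to the isopropoxy group and close ring C, giving the chromone A1 with hydrogen evolved at the cathode; removal of the isopropyl group would then give 11.
- Merits: ring A needs only two oxygens at the start, no 2-oxygen has to be protected, and no chemical oxidant is used.
- Weak points: an anodic C–O closure of an enol oxygen onto an arene C–H to make a pyranone has no close precedent on this substrate class. The C–H to be attacked is ortho to the deactivating acyl group. The trimethoxyphenyl ring and the enol compete for oxidation, and A1 is about as oxidisable as A2. The second ortho position of the acyl group is also open. A2 itself would still have to be made by chemistry of the kind used here.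
- Comparison: this road is better in the cost of its ring-A building block and in avoiding benzyl groups. The chosen plan sets against it that O1 is bought with compound 1 and every step has close precedent.

**Alternative 2:** Cut of three bonds of ring A (C5–C6, C4a–C8a, C8–C8a). In a Dötz benzannulation the chromium carbene complex A5 would combine with the terminal alkyne A4 and one CO ligand to give the hydroquinone monoether A3, with the phenol at C8a and the benzyl ether at C6.
- Merits: ring A is built with full regiocontrol, and its two hydroquinone oxygens emerge differentiated, which would help if analogues at C6 were wanted.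
- Weak points: stoichiometric chromium, separate syntheses of A4 and A5, and after the annulation still desilylation, oxidation of the benzylic alcohol, insertion of C2 and debenzylation. The arene that this effort builds is available ready-made.
- Comparison: the road is more flexible. The chosen plan sets five steps from bought aromatics against it and has no need to tell the two oxygens apart.

**Alternative 3:** Cut of O1–C8a and C4–C4a. CsF would release the aryne A9 from the silyl triflate A8. The enolate oxygen of the formyl arylacetate A7 would add at C8a, steered by the chlorine on C5, and the aryl anion would attack the ester to close ring C, giving the chlorochromone A6. Hydrogenolysis would then have to remove both chlorine and benzyl.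
- Merits: two bonds and ring C in one convergent step from fragments of similar size, with the regiochemistry set by the halogen.
- Weak points: A8 is a pentasubstituted arene that needs several steps. 1,3-Dicarbonyl enolates tend to attack arynes through carbon (acyl-alkylation) rather than oxygen. The extra chlorine must be removed on a chromone whose C2=C3 bond is itself reducible.
- Comparison: this road is the more convergent. The chosen plan sets against it simple fragments, no auxiliary halogen and no O- versus C-selectivity question.

Key step: step 4

Assumption: 1 is bought as such (it is sold as a natural-product acetophenone); 5, 7 and 10 are racemic or diastereomer mixtures, which is immaterial because 11 has no stereocentre.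

## Route

Step 1
Reactants: 1 2',5'-dihydroxy-4'-methoxyacetophenone; 2 benzyl bromide (two equivalents enter the product)
Product: 3 1-[2,5-bis(benzyloxy)-4-methoxyphenyl]ethan-1-one
Conditions: BnBr (2.5 equiv), K2CO3 (4 equiv), KI (cat.), DMF, N2, 70 °C
Reagents that add atoms: benzyl bromide (the second equivalent that enters the product), BrCc1ccccc1
Why: Double Williamson ether synthesis in which each phenol takes up one benzyl group from 2; the 5-hydroxyl reacts readily and the chelated 2-hydroxyl follows in DMF at 70 °C with iodide catalysis, while exclusion of air keeps the para-dihydroxy ring of 1 from being oxidised in base.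

Step 2
Reactants: 3 1-[2,5-bis(benzyloxy)-4-methoxyphenyl]ethan-1-one; 4 3,4,5-trimethoxybenzaldehyde
Product: 6 (E)-1-[2,5-bis(benzyloxy)-4-methoxyphenyl]-3-(3,4,5-trimethoxyphenyl)prop-2-en-1-one, via racemic aldol adduct 5 (not isolated)
Conditions: KOH (50% aq.), EtOH–THF, rt
Reagents that add atoms: none
Why: Claisen–Schmidt condensation; the methyl ketone enolate adds to the non-enolisable aldehyde and aldol 5 loses water by E1cB to the conjugated enone, which should form as the thermodynamically preferred E isomer; benzyl and methyl ethers are inert to hydroxide.

Step 3
Reactants: 6 (E)-1-[2,5-bis(benzyloxy)-4-methoxyphenyl]-3-(3,4,5-trimethoxyphenyl)prop-2-en-1-one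
Product: 7 racemic trans-[2,5-bis(benzyloxy)-4-methoxyphenyl][3-(3,4,5-trimethoxyphenyl)oxiran-2-yl]methanone (the 2R,3S enantiomer is drawn)
Conditions: 30% aq. H2O2, 2 M aq. NaOH, MeOH–THF, 0 °C to rt
Reagents that add atoms: hydrogen peroxide, OO
Why: Weitz–Scheffer nucleophilic epoxidation; hydroperoxide adds to the β-carbon and the enolate closes on oxygen with loss of hydroxide, free rotation in the enolate placing the two large groups trans, and the product is racemic because no chiral reagent is present; with the 2-oxygen benzylated no phenoxide can divert the intermediate to an Algar–Flynn–Oyamada flavonol.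

Step 4
Reactants: 7 racemic trans-[2,5-bis(benzyloxy)-4-methoxyphenyl][3-(3,4,5-trimethoxyphenyl)oxiran-2-yl]methanone
Product: 8 3-[2,5-bis(benzyloxy)-4-methoxyphenyl]-3-oxo-2-(3,4,5-trimethoxyphenyl)propanal (largely enolised, configurationally labile)
Conditions: BF3·OEt2 (1.5 equiv), dry CH2Cl2, 0 °C; then ice-water; product used crude
Reagents that add atoms: none
Why: BF3 binds the oxirane oxygen and the C–O bond at the carbon bearing ring B lengthens, since positive charge there is benzylic whereas the other oxirane carbon is next to a carbonyl and cannot carry it. The aroyl group on the neighbouring carbon then moves with its bonding pair to this electron-poor carbon (a 1,2-acyl shift of the Meinwald or semipinacol kind), creating the bond that is C3–C4 of 11, and the carbon it leaves, still bound to the boron-complexed oxygen, becomes the aldehyde that is C2. The closest known reaction type is the BF3-promoted rearrangement of chalcone epoxides to α-formyl deoxybenzoins, which is also known for 2'-benzyloxy substrates. No ring is closed. The one sp3 stereocentre of 8 lies between two carbonyl groups and is lost to the chelated enol, so neither the racemic nature nor the relative configuration of 7 matters. The step needs opening at the benzylic carbon only and migration of acyl in preference to hydride (which would give the 1,2-diketone); the first is secured by ring B set against the carbonyl, the second by the known preference for acyl migration in these cations, helped by low temperature and a non-nucleophilic solvent that also disfavour fluoride capture. Because the 2-oxygen is an ether and not a phenol it cannot open the epoxide to flavonol or aurone products, and short exposure at 0 °C should leave benzyl and methyl ethers intact; 8 is not chromatographed because α-formyl ketones lose the formyl group on base or silica.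

Step 5
Reactants: 8 3-[2,5-bis(benzyloxy)-4-methoxyphenyl]-3-oxo-2-(3,4,5-trimethoxyphenyl)propanal
Product: 11 6-hydroxy-7-methoxy-3-(3,4,5-trimethoxyphenyl)-4H-chromen-4-one (target), via debenzylated keto aldehyde 9 (not isolated), via 2-hydroxyisoflavanone hemiacetal 10 (not isolated)
Conditions: H2 (1 atm), 10% Pd/C, EtOAc, rt; filter; then conc. HCl (cat.), MeOH, 50 °C
Reagents that add atoms: none
Why: Hydrogenolysis of the two aryl benzyl ethers gives 9, whose 2-hydroxyl adds at once to the aldehyde (6-exo-trig hemiacetal formation) to give 10, and acid-catalysed cyclodehydration then gives the conjugated 4-pyranone; stopping hydrogen uptake at two equivalents in a neutral solvent keeps C2 at the non-reducible hemiacetal stage, and methyl ethers are untouched.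

## Compound list

1 | 2',5'-dihydroxy-4'-methoxyacetophenone [1-(2,5-dihydroxy-4-methoxyphenyl)ethan-1-one] | CC(=O)c1cc(O)c(OC)cc1O | starting material
2 | benzyl bromide | BrCc1ccccc1 | starting material
3 | 1-[2,5-bis(benzyloxy)-4-methoxyphenyl]ethan-1-one | CC(=O)c1cc(OCc2ccccc2)c(OC)cc1OCc1ccccc1 | intermediate
4 | 3,4,5-trimethoxybenzaldehyde | COc1cc(C=O)cc(OC)c1OC | starting material
5 | racemic 1-[2,5-bis(benzyloxy)-4-methoxyphenyl]-3-hydroxy-3-(3,4,5-trimethoxyphenyl)propan-1-one (forms in the flask, not isolated) | COc1cc(OCc2ccccc2)c(C(=O)CC(O)c2cc(OC)c(OC)c(OC)c2)cc1OCc1ccccc1 | intermediate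
6 | (E)-1-[2,5-bis(benzyloxy)-4-methoxyphenyl]-3-(3,4,5-trimethoxyphenyl)prop-2-en-1-one | COc1cc(OCc2ccccc2)c(C(=O)/C=C/c2cc(OC)c(OC)c(OC)c2)cc1OCc1ccccc1 | intermediate
7 | racemic trans-[2,5-bis(benzyloxy)-4-methoxyphenyl][3-(3,4,5-trimethoxyphenyl)oxiran-2-yl]methanone (the 2R,3S enantiomer is drawn) | COc1cc(OCc2ccccc2)c(C(=O)[C@@H]2O[C@H]2c2cc(OC)c(OC)c(OC)c2)cc1OCc1ccccc1 | intermediate
8 | 3-[2,5-bis(benzyloxy)-4-methoxyphenyl]-3-oxo-2-(3,4,5-trimethoxyphenyl)propanal (enolisable, no fixed configuration) | COc1cc(OCc2ccccc2)c(C(=O)C(C=O)c2cc(OC)c(OC)c(OC)c2)cc1OCc1ccccc1 | intermediate
9 | 3-(2,5-dihydroxy-4-methoxyphenyl)-3-oxo-2-(3,4,5-trimethoxyphenyl)propanal (forms in the flask, not isolated) | COc1cc(O)c(C(=O)C(C=O)c2cc(OC)c(OC)c(OC)c2)cc1O | intermediate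
10 | 2,6-dihydroxy-7-methoxy-3-(3,4,5-trimethoxyphenyl)chroman-4-one, mixture of diastereomers (forms in the flask, not isolated) | COc1cc2c(cc1O)C(=O)C(c1cc(OC)c(OC)c(OC)c1)C(O)O2 | intermediate
11 | 6-hydroxy-7-methoxy-3-(3,4,5-trimethoxyphenyl)-4H-chromen-4-one | COc1cc2occ(-c3cc(OC)c(OC)c(OC)c3)c(=O)c2cc1O | target

## Step count and risk

Total step count: 5. Longest linear sequence: 5 steps (1 → 3 → 6 → 7 → 8 → 11).

**Step 4 (key step).**
- Risk: hydride may shift instead of the aroyl group, because the 4-methoxy group of ring B is twisted by its two neighbours and stabilises the cation less than a lone para-methoxy group would.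
- Risk: the ortho benzyloxy oxygen may take part in opening the epoxide, with loss of benzyl and closure to flavonol-type material.
- Risk: fluoride may be captured by the cation, or the formyl group lost on work-up.
- Fallback: it sets out from chalcone 6 and forms the C3–aryl bond instead of C3–C4. Oxidative rearrangement with PhI(OAc)2 and catalytic H2SO4 in MeOH–HC(OMe)3 (the trivalent-iodine counterpart of the thallium trinitrate, Tl(NO3)3, chalcone rearrangement) should add methanol and iodine across the enone. Ring B then shifts from the β- to the α-carbon with loss of iodobenzene, giving racemic 1-[2,5-bis(benzyloxy)-4-methoxyphenyl]-3,3-dimethoxy-2-(3,4,5-trimethoxyphenyl)propan-1-one F1. Brief treatment with dilute HCl in THF–water frees the aldehyde, and the route is rejoined at 8, bypassing 7.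

**Step 5.**
- Risk: over-reduction, either of the enol double bond of 8 and 9 before the hemiacetal forms or of the C2=C3 bond if dehydration begins on the catalyst.
- Risk: loss of the formyl group from 9, or air oxidation of the free hydroquinone ring before ring C is closed.
- Fallback: it sets out from 8 and avoids hydrogen altogether. BCl3 with pentamethylbenzene as benzyl-cation scavenger in CH2Cl2 at −78 °C should cleave both aryl benzyl ethers, the chelated 2-ether first, while leaving methyl ethers that are not ortho to a carbonyl. A methanol quench and warming let the HCl formed carry the material through 9 and 10 to 11, where the route ends. This fallback makes no compound beyond those already listed (entry F0).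

**Step 3.**
- Risk: slow conjugate addition of hydroperoxide to an electron-rich, poorly soluble enone.
- Risk: retro-aldol cleavage on long exposure to alkali, or acid-catalysed opening of the benzylic epoxide during purification.
- Fallback: it sets out from acetophenone 3 and builds the epoxide by C–C bond formation. α-Bromination with CuBr2 in EtOAc–CHCl3 at reflux should give 1-[2,5-bis(benzyloxy)-4-methoxyphenyl]-2-bromoethan-1-one F2. Darzens condensation of F2 with aldehyde 4 (NaOMe, MeOH–THF, 0 °C) then gives the trans epoxide directly, and the route is rejoined at 7, bypassing 6.

## Further compounds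

F1 | step 4 | racemic 1-[2,5-bis(benzyloxy)-4-methoxyphenyl]-3,3-dimethoxy-2-(3,4,5-trimethoxyphenyl)propan-1-one | COc1cc(OCc2ccccc2)c(C(=O)C(C(OC)OC)c2cc(OC)c(OC)c(OC)c2)cc1OCc1ccccc1
F0 | step 5 | none | none
F2 | step 3 | 1-[2,5-bis(benzyloxy)-4-methoxyphenyl]-2-bromoethan-1-one | COc1cc(OCc2ccccc2)c(C(=O)CBr)cc1OCc1ccccc1
A1 | alternative 1 | 6-isopropoxy-7-methoxy-3-(3,4,5-trimethoxyphenyl)-4H-chromen-4-one | COc1cc2occ(-c3cc(OC)c(OC)c(OC)c3)c(=O)c2cc1OC(C)C
A2 | alternative 1 | 3-(3-isopropoxy-4-methoxyphenyl)-3-oxo-2-(3,4,5-trimethoxyphenyl)propanal | COc1ccc(C(=O)C(C=O)c2cc(OC)c(OC)c(OC)c2)cc1OC(C)C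
A3 | alternative 2 | racemic 4-(benzyloxy)-2-[1-(tert-butyldimethylsilyloxy)-2-(3,4,5-trimethoxyphenyl)ethyl]-5-methoxyphenol | COc1cc(O)c(C(O[Si](C)(C)C(C)(C)C)Cc2cc(OC)c(OC)c(OC)c2)cc1OCc1ccccc1
A4 | alternative 2 | racemic tert-butyldimethyl{[1-(3,4,5-trimethoxyphenyl)but-3-yn-2-yl]oxy}silane | C#CC(O[Si](C)(C)C(C)(C)C)Cc1cc(OC)c(OC)c(OC)c1
A5 | alternative 2 | pentacarbonyl[(benzyloxy)(1-methoxyethenyl)carbene]chromium, (CO)5Cr=C(OBn)C(OMe)=CH2 | C=C(OC)C(OCc1ccccc1)=[Cr](=C=O)(=C=O)(=C=O)(=C=O)=C=O
A6 | alternative 3 | 6-(benzyloxy)-5-chloro-7-methoxy-3-(3,4,5-trimethoxyphenyl)-4H-chromen-4-one | COc1cc2occ(-c3cc(OC)c(OC)c(OC)c3)c(=O)c2c(Cl)c1OCc1ccccc1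
A7 | alternative 3 | methyl 3-oxo-2-(3,4,5-trimethoxyphenyl)propanoate (reacts as its enolate) | COC(=O)C(C=O)c1cc(OC)c(OC)c(OC)c1
A8 | alternative 3 | 4-(benzyloxy)-3-chloro-5-methoxy-2-(trimethylsilyl)phenyl trifluoromethanesulfonate | COc1cc(OS(=O)(=O)C(F)(F)F)c([Si](C)(C)C)c(Cl)c1OCc1ccccc1
A9 | alternative 3 | 4-(benzyloxy)-3-chloro-5-methoxybenzyne (1,2-didehydrobenzene, transient) | COC1=CC#CC(Cl)=C1OCc1ccccc1
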